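The earlier runs and the new flask come from a simulation on assumed constants; the scatter is artificial.

Late in both earlier runs Z and J no longer add up to the charge, so before reckoning a new flask under held gas D, I must find out which of the two readings serves for the J asked.

| flask | Z | D | remark | time |
|---|---|---|---|---|
| alpha | 0.010 M | 7.8 mM (held) | run made earlier |  |
| theta | 0.040 M | 7.8 mM (held) | run made earlier |  |
| flask | 0.020 M | 7.8 mM (held) |  | 6.0 h |

- alpha (time / h: J / %, Z / %): 0.500: 2, 96; 0.833: 8, 92; 1.33: 14, 88; 2.00: 27, 73; 3.00: 38, 59; 5.00: 56, 35; 8.00: 72, 9
- theta (time / h: J / %, Z / %): 0.417: 2, 102; 1.00: 0, 96; 2.00: 6, 90; 3.00: 8, 83; 4.00: 13, 79; 6.00: 16, 64; 8.00: 26, 54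

(scatter of a reading: 2 percentage points)

- at the start none of D is in solution

1. the J standing at 6.0 h, as a percentage of the Z charged
2. the change that raises the amount of J at 6.0 h, in percent of the Z charged most ("none" if none brings more than 2 percentage points) (maple / alder / none)
3. amount of J at 6.0 h, in percent of the Z charged, after maple

- maple: doubling the saturation concentration of D, all else as stated
- alder: doubling the transfer coefficient of D, all else as stated

D is not a charge but a supply: it is held, its saturation of 7.8 mM caps what stands dissolved, and none is dissolved at the start. After the lag, its balance says that passage into solution, proportional to saturation minus c(D), equals use by reaction. If that passage is the rate-limiting step, J rises at a rate that ignores c(Z).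

I test this in two ways. By J gained, alpha at 3.00 h gives 1.27 mM h⁻¹ and theta at 8.00 h gives 1.30 mM h⁻¹, close although the charges differ by a factor of 4.00. By Z lost, alpha gives 1.37 mM h⁻¹, near its J figure, but theta gives 2.30 mM h⁻¹, faster than its J rate. At 8.00 h, the sum of Z and J in theta falls 8.00 mM short of the charge, against 1.90 mM in alpha at 8.00 h. These readings do not tell whether that gap was lost from Z or from J, but Z lost overstates what stands as J, so for the J asked it is the way that cheats.

I keep 1.28 mM h⁻¹, the mean of the J figures, and call it w, the net rate at which J accumulates under the gas supply. For the flask, w gives 38.5% at 6.0 h. Maple doubles the saturation and so the passage, and the flask's charge is twice alpha's, so the maple flask should follow alpha, which I interpolate to 61.3% at that time. Alder brings c(D) nearer saturation, so I place it slightly behind maple.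

The forecast, holding that “the absolute rates barely depend on Z”, gives 33%, below my figure, with maple best at 60%.

The flask gives 39.6%, 1.1 percentage points above w's figure. Maple reaches 64.1%, gaining 24 points against 22 points for alder.

    Z + J → L (k = 3.60 M⁻¹ h⁻¹)
    D ⇌ X, rate k2*(csat - [X]) (kL = 0.240 h⁻¹)
    X + J → Q (k = 25.0 M⁻¹ h⁻¹)
    Z + X → J (k = 220 M⁻¹ h⁻¹)

At 6.00 h the flask holds 11.7% as L, each L counting as two Z, beside 39.6% as J. For the same charge read at 10 h, w gives 64.2%, and that neighbour stands at 55.8% with 17.5% of its Z left.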